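The leftover substrate in Thursday's flask is what I reckon from: 77.0% stands at 50.0 s, which gives a pseudo-first-order constant of 0.00523 /s, and the reading at 30.0 s gives 0.00518 /s. A straight line fits these readings too, so taking substrate as the concentration that sets the order is my bet.

all flasks: substrate 26 mM; initiator 2.5 mol%

| charge | partner | protic impurity | remark | time |
|---|---|---|---|---|
| Thursday's | 1.2 equiv | 13 mM | the very flask that is asked about, followed so far |  |
| flask | 1.20 equiv | 13.0 mM |  | 3.0 min |

Thursday's run (percent of the substrate charged)

| time / s | target / % | substrate / % |
|---|---|---|
| 10.0 | 4.0 | 94.4 |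
| 20.0 | 9.1 | 90.1 |
| 30.0 | 13.2 | 85.6 |
| 40.0 | 17.8 | 80.5 |
| 50.0 | 21.1 | 77.0 |

(standard deviation of a reading: 0.5 percentage points)

* concentration of target at 3.0 min, in mM
* concentration of substrate at 3.0 min, in mM
* concentration of over-reaction product at 3.0 min, in mM

I fold this into one decay count, the constant times the reaction time, which says how many e-fold falls I expect of the substrate in that time: 0.941. On that bet I reckon 39.0% of the substrate left, 10.1 mM, and 15.9 mM reacted. Was one number enough? Leaving homo dimer aside, if the protic impurity took its full charge of partner, 18.2 mM of partner would remain, just above that demand, so on this sum the bet holds, narrowly. But the count gives no split of the reacted substrate between target and over-reaction product.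

The forecast, holding that “Rate order is not resolved by these data”, gives 12.5 mM target, 12 mM substrate and 0.7 mM over-reaction product, with its substrate above mine. The flask gives 12.1 mM target, 10.3 mM substrate and 3.61 mM over-reaction product.

    initiator → 2 initiating radical (k = 2.30 × 10⁻⁴ /s)
    2 first chain carrier → ended chains A (k = 7.90 × 10⁶ /M/s)
    partner + protic impurity → quenched reagent (k = 0.160 /M/s)
    partner + first chain carrier → target + second chain carrier (k = 5.70 × 10⁵ /M/s)
    target → over-reaction product (k = 0.00260 /s)
    2 second chain carrier → ended chains B (k = 2.00 × 10⁸ /M/s)
    substrate + initiating radical → capped initiator + first chain carrier (k = 8.30 × 10⁵ /M/s)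
    substrate + second chain carrier → released group + first chain carrier (k = 1.90 × 10⁵ /M/s)
    2 partner → homo dimer (k = 0.0900 /M/s)

The neighbour charged with 6.5 mM of substrate keeps the equivalents and loadings, so it holds a quarter of the initiator. The scheme ends second chain carrier in pairs, and I scale the count with the root of that charge: 0.470, leaving 62.5%. That neighbour's second chain carrier reads 1.33 × 10⁻⁵ mM, half of the asked flask's at the same time, and it holds 62.9% of its substrate, 4.09 mM.

Readings and results stem from a simulated flask on assumed constants; noise was put on by code.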